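**Retrosynthetic overview**

1. The quaternary ring carbon is made last, by asymmetric dearomative prenylation of a fully substituted acylphloroglucinol. The ring–CH2 bond before it comes from a three-component reductive alkylation of (S)-2-methylbutanoyl-methylphloroglucinol with a cyclopentanecarbaldehyde.
2. The aldehyde comes from a cyclopentene ester. Hydroxyl-directed epoxidation anti to the isopropenyl group, then intramolecular hydride opening, set the two remaining cyclopentane stereocentres.
3. The cyclopentene is made by contraction of the six-membered ring of (R)-carvone through a photochemical Wolff rearrangement of 6-diazocarvone. All ten carvone carbons are kept, and the extruded carbonyl carbon C1 becomes the CH2 linker.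
4. Enabling feature: in the cyclohexenone ring the C1 carbonyl sits between the diazo carbon C6 (next to the isopropenyl-bearing C5) and the methyl-bearing alkenyl carbon C2. The ring holds C=O and C=N2 s-cis, so C2 is the only group that can migrate, and it lands on C6.
5. Ring order: carvone ring (bought) → cyclopentene (step 2) → aromatic ring (bought), joined and dearomatised at the end.

Key step: step 2

Assumption: the enantiomer of the bisphosphine ligand used in step 10 is the one delivering the prenyl group to the ring face that gives the 6R quaternary carbon.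
Remark: 2 is drawn as its hydrogen-bonded enol; 5 is a mixture of epimers at the ester-bearing carbon, which is erased in the same pot.

**Route**

Step 1
Reactants: 1 (R)-(−)-carvone
Product: 3 (5S)-6-diazo-2-methyl-5-(prop-1-en-2-yl)cyclohex-2-en-1-one, via trifluoroacetyl enol 2 (not isolated)
Conditions: LiN(SiMe3)2, THF, −78 °C; CF3CO2CH2CF3; aq. HCl work-up; then MeSO2N3, Et3N, H2O, MeCN, rt
Reagents that add atoms: methanesulfonyl azide, CS(=O)(=O)N=[N+]=[N-]
Why: Regitz-type detrifluoroacetylative diazo transfer: the kinetic α'-enolate (C6 is the only enolisable α-carbon on that side of the carbonyl) is C-trifluoroacetylated and the activated position then takes up N2 from the sulfonyl azide with loss of the trifluoroacetyl group, leaving the C5 stereocentre untouched and creating none.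

Step 2
Reactants: 3 (5S)-6-diazo-2-methyl-5-(prop-1-en-2-yl)cyclohex-2-en-1-one
Product: 6 methyl (5S)-2-methyl-5-(prop-1-en-2-yl)cyclopent-1-ene-1-carboxylate, via vinylketene 4 (not isolated), via deconjugated ester 5 (not isolated)
Conditions: hν (350 nm, Pyrex), MeOH, rt; then NaOMe (cat.), MeOH, rt
Reagents that add atoms: methanol, CO
Why: Irradiation expels N2 from the cyclic α'-diazo enone and, in concert, the alkenyl carbon C2 shifts from the carbonyl carbon C1 to the diazo carbon C6 (photochemical Wolff rearrangement), so the six-membered ring contracts to a cyclopentene and C1 is extruded as the exocyclic vinylketene 4; methanol adds to the ketene and catalytic NaOMe moves the ring double bond into conjugation through the dienolate, giving the tetrasubstituted enoate 6. The closest known reaction type is the photo-Wolff ring contraction of cyclic 2-diazo ketones, including α'-diazo enones that give vinylketenes. The five-membered ring is closed by the 1,2-carbon shift itself (the C2–C6 bond forms as C1–C2 breaks), a ring contraction by one atom and not a cyclisation. No new stereocentre survives: the isopropenyl-bearing carbon (C5 of carvone) is only the neighbour of the migration terminus and keeps its configuration, while the transient ester-bearing stereocentre of 5 is erased by the conjugation. The step needs exclusive migration of C2 and conjugation toward the methyl-bearing carbon; the first is secured because the ring holds C=O and C=N2 s-cis and C1 carries no other substituent, the second because the dienolate of 5 can be protonated only at its α- or γ-carbon, never at the isopropenyl-bearing carbon.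

Step 3
Reactants: 6 methyl (5S)-2-methyl-5-(prop-1-en-2-yl)cyclopent-1-ene-1-carboxylate
Product: 7 [(5S)-2-methyl-5-(prop-1-en-2-yl)cyclopent-1-en-1-yl]methanol
Conditions: iBu2AlH, CH2Cl2, −78 °C → 0 °C; aq. potassium sodium tartrate
Reagents that add atoms: none
Why: Low-temperature 1,2-reduction of the α,β-unsaturated ester with iBu2AlH gives the allylic alcohol and leaves both alkenes and the stereocentre untouched.

Step 4
Reactants: 7 [(5S)-2-methyl-5-(prop-1-en-2-yl)cyclopent-1-en-1-yl]methanol
Product: 8 [(1R,2S,5R)-5-methyl-2-(prop-1-en-2-yl)-6-oxabicyclo[3.1.0]hexan-1-yl]methanol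
Conditions: VO(acac)2 (cat.), tBuOOH, CH2Cl2, 0 °C → rt
Reagents that add atoms: tert-butyl hydroperoxide, CC(C)(C)OO
Why: Hydroxyl-directed epoxidation of an allylic alcohol (VO(acac)2/tBuOOH) reacts only at the ring double bond and delivers oxygen to the face opposite the neighbouring isopropenyl group, which sets both epoxide carbons (tertiary C–O anti, methyl syn to isopropenyl).

Step 5
Reactants: 8 [(1R,2S,5R)-5-methyl-2-(prop-1-en-2-yl)-6-oxabicyclo[3.1.0]hexan-1-yl]methanol
Product: 9 (1R,2R,3R)-2-(hydroxymethyl)-1-methyl-3-(prop-1-en-2-yl)cyclopentan-1-ol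
Conditions: NaAlH2(OCH2CH2OMe)2, THF, 0 °C → rt
Reagents that add atoms: none
Why: Regioselective reductive opening of a 2,3-epoxy alcohol: the primary alkoxy-aluminate delivers hydride intramolecularly to the nearer epoxide carbon by SN2 with inversion, which sets the ring CH stereocentre (hydroxymethyl ends cis to the tertiary OH and trans to isopropenyl) and leaves the tertiary C–O bond in place.

Step 6
Reactants: 9 (1R,2R,3R)-2-(hydroxymethyl)-1-methyl-3-(prop-1-en-2-yl)cyclopentan-1-ol
Product: 10 triethyl{[(1R,2R,5R)-2-methyl-5-(prop-1-en-2-yl)-2-(triethylsilyloxy)cyclopentyl]methoxy}silane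
Conditions: Et3SiOTf, 2,6-lutidine, CH2Cl2, −78 °C → 0 °C
Reagents that add atoms: triethylsilyl trifluoromethanesulfonate, CC[Si](CC)(CC)OS(=O)(=O)C(F)(F)F
Why: Silyl triflate with 2,6-lutidine silylates both the primary and the hindered tertiary hydroxyl (silyl ether formation) without affecting any stereocentre.

Step 7
Reactants: 10 triethyl{[(1R,2R,5R)-2-methyl-5-(prop-1-en-2-yl)-2-(triethylsilyloxy)cyclopentyl]methoxy}silane
Product: 11 (1S,2R,5R)-2-methyl-5-(prop-1-en-2-yl)-2-(triethylsilyloxy)cyclopentane-1-carbaldehyde
Conditions: (COCl)2, DMSO, CH2Cl2, −78 °C → −40 °C; then Et3N, −78 °C → 0 °C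
Reagents that add atoms: none
Why: Under Swern conditions a primary triethylsilyl ether is attacked at oxygen by chlorodimethylsulfonium chloride and oxidised directly to the aldehyde while the hindered tertiary silyl ether survives, and the α-stereocentre is safe because it already holds the more stable configuration (formyl trans to both flanking carbon substituents).

Step 8
Reactants: 12 2,4,6-trihydroxytoluene; 13 (S)-2-methylbutanoic acid
Product: 15 (2S)-2-methyl-1-(2,4,6-trihydroxy-3-methylphenyl)butan-1-one, via acid chloride 14 (not isolated)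
Conditions: (COCl)2, DMF (cat.), CH2Cl2, 0 °C → rt; then 12, AlCl3, PhNO2/CH2Cl2, 0 °C → rt
Reagents that add atoms: none
Why: Friedel–Crafts acylation of the highly activated arene, whose two free positions are equivalent, with the acid chloride made in situ gives one mono-ketone, and keeping the temperature low preserves the α-stereocentre that comes from the chiral pool.

Step 9
Reactants: 11 (1S,2R,5R)-2-methyl-5-(prop-1-en-2-yl)-2-(triethylsilyloxy)cyclopentane-1-carbaldehyde; 15 (2S)-2-methyl-1-(2,4,6-trihydroxy-3-methylphenyl)butan-1-one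
Product: 17 (2S)-1-(2,4,6-trihydroxy-3-methyl-5-{[(1S,2R,5R)-2-methyl-5-(prop-1-en-2-yl)-2-(triethylsilyloxy)cyclopentyl]methyl}phenyl)-2-methylbutan-1-one, via quinone methide 16 (not isolated)
Conditions: L-proline (cat.), diethyl 2,6-dimethyl-1,4-dihydropyridine-3,5-dicarboxylate, CH2Cl2/EtOH, rt
Reagents that add atoms: none
Why: Three-component reductive alkylation: amine-catalysed Knoevenagel-type condensation at the only free ring carbon gives an ortho-quinone methide that the dihydropyridine reduces in situ by hydride transfer, so exactly one CH2 link forms and no stereocentre is created or lost (the aldehyde α-carbon is already in its more stable configuration).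

Step 10
Reactants: 17 (2S)-1-(2,4,6-trihydroxy-3-methyl-5-{[(1S,2R,5R)-2-methyl-5-(prop-1-en-2-yl)-2-(triethylsilyloxy)cyclopentyl]methyl}phenyl)-2-methylbutan-1-one
Product: 18 (6R)-3,5-dihydroxy-6-methyl-6-(3-methylbut-2-en-1-yl)-2-[(2S)-2-methylbutanoyl]-4-{[(1S,2R,5R)-2-methyl-5-(prop-1-en-2-yl)-2-(triethylsilyloxy)cyclopentyl]methyl}cyclohexa-2,4-dien-1-one
Conditions: Pd2(dba)3·CHCl3 (cat.), N,N'-(trans-cyclohexane-1,2-diyl)bis[2-(diphenylphosphanyl)benzamide] (cat., enantiomer giving 6R), prenyl acetate, Cs2CO3, THF, 0 °C → rt; pH 4 buffer work-up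
Reagents that add atoms: 3-methylbut-2-en-1-yl acetate (prenyl acetate), CC(=O)OCC=C(C)C
Why: Tsuji–Trost allylic alkylation used as an asymmetric dearomatisation: the phenoxide attacks the unsubstituted terminus of the 1,1-dimethylallyl–palladium complex through the methyl-bearing ring carbon (the other alkyl-bearing carbon is shielded by its β-branched side chain and O-prenylation is reversible under zerovalent palladium), and the chiral ligand selects the ring face, which sets the quaternary stereocentre.

Step 11
Reactants: 18 (6R)-3,5-dihydroxy-6-methyl-6-(3-methylbut-2-en-1-yl)-2-[(2S)-2-methylbutanoyl]-4-{[(1S,2R,5R)-2-methyl-5-(prop-1-en-2-yl)-2-(triethylsilyloxy)cyclopentyl]methyl}cyclohexa-2,4-dien-1-one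
Product: 19 (6R)-3,5-dihydroxy-4-{[(1S,2R,5R)-2-hydroxy-2-methyl-5-(prop-1-en-2-yl)cyclopentyl]methyl}-6-methyl-6-(3-methylbut-2-en-1-yl)-2-[(2S)-2-methylbutanoyl]cyclohexa-2,4-dien-1-one (CNP0299585.2)
Conditions: HF·pyridine, pyridine, THF, 0 °C → rt
Reagents that add atoms: none
Why: Fluoride cleavage of the tertiary silyl ether (desilylation) with pyridine-buffered HF·pyridine avoids free acid that could ionise the tertiary alcohol or add it to an alkene, and touches no stereocentre.

**Compound list**

1 | (R)-(−)-carvone, (5R)-2-methyl-5-(prop-1-en-2-yl)cyclohex-2-en-1-one | CC1=CC[C@H](CC1=O)C(C)=C | starting material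
2 | (5S,6Z)-2-methyl-5-(prop-1-en-2-yl)-6-(2,2,2-trifluoro-1-hydroxyethylidene)cyclohex-2-en-1-one (enol form of the 6-trifluoroacetyl ketone) | CC1=CC[C@H](/C(=C(/O)C(F)(F)F)C1=O)C(C)=C | intermediate (not isolated)
3 | (5S)-6-diazo-2-methyl-5-(prop-1-en-2-yl)cyclohex-2-en-1-one | CC1=CC[C@H](C(=[N+]=[N-])C1=O)C(C)=C | intermediate
4 | 2-[(5S)-2-methyl-5-(prop-1-en-2-yl)cyclopent-2-en-1-ylidene]ethen-1-one (vinylketene) | O=C=C1C(C)=CC[C@H]1C(C)=C | intermediate (not isolated)
5 | methyl (1RS,5R)-2-methyl-5-(prop-1-en-2-yl)cyclopent-2-ene-1-carboxylate (mixture of epimers at C1) | COC(=O)C1C(C)=CC[C@H]1C(C)=C | intermediate (not isolated)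
6 | methyl (5S)-2-methyl-5-(prop-1-en-2-yl)cyclopent-1-ene-1-carboxylate | COC(=O)C1=C(C)CC[C@H]1C(C)=C | intermediate
7 | [(5S)-2-methyl-5-(prop-1-en-2-yl)cyclopent-1-en-1-yl]methanol | OCC1=C(C)CC[C@H]1C(C)=C | intermediate
8 | [(1R,2S,5R)-5-methyl-2-(prop-1-en-2-yl)-6-oxabicyclo[3.1.0]hexan-1-yl]methanol (epoxide anti to isopropenyl) | OC[C@@]12O[C@]1(C)CC[C@H]2C(C)=C | intermediate
9 | (1R,2R,3R)-2-(hydroxymethyl)-1-methyl-3-(prop-1-en-2-yl)cyclopentan-1-ol | C=C(C)[C@@H]1CC[C@@](C)(O)[C@H]1CO | intermediate
10 | triethyl{[(1R,2R,5R)-2-methyl-5-(prop-1-en-2-yl)-2-(triethylsilyloxy)cyclopentyl]methoxy}silane | C=C(C)[C@@H]1CC[C@@](C)(O[Si](CC)(CC)CC)[C@H]1CO[Si](CC)(CC)CC | intermediate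
11 | (1S,2R,5R)-2-methyl-5-(prop-1-en-2-yl)-2-(triethylsilyloxy)cyclopentane-1-carbaldehyde | C=C(C)[C@@H]1CC[C@@](C)(O[Si](CC)(CC)CC)[C@H]1C=O | intermediate
12 | 2,4,6-trihydroxytoluene (2-methylbenzene-1,3,5-triol) | Cc1c(O)cc(O)cc1O | starting material
13 | (S)-2-methylbutanoic acid | CC[C@H](C)C(=O)O | starting material
14 | (S)-2-methylbutanoyl chloride | CC[C@H](C)C(=O)Cl | intermediate (not isolated)
15 | (2S)-2-methyl-1-(2,4,6-trihydroxy-3-methylphenyl)butan-1-one | CC[C@H](C)C(=O)c1c(O)cc(O)c(C)c1O | intermediate
16 | 3,5-dihydroxy-2-methyl-4-[(2S)-2-methylbutanoyl]-6-{[(1S,2R,5R)-2-methyl-5-(prop-1-en-2-yl)-2-(triethylsilyloxy)cyclopentyl]methylidene}cyclohexa-2,4-dien-1-one (ortho-quinone methide, alkene geometry not defined) | C=C(C)[C@@H]1CC[C@@](C)(O[Si](CC)(CC)CC)[C@H]1C=C1C(=O)C(C)=C(O)C(C(=O)[C@@H](C)CC)=C1O | intermediate (not isolated)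
17 | (2S)-1-(2,4,6-trihydroxy-3-methyl-5-{[(1S,2R,5R)-2-methyl-5-(prop-1-en-2-yl)-2-(triethylsilyloxy)cyclopentyl]methyl}phenyl)-2-methylbutan-1-one | C=C(C)[C@@H]1CC[C@@](C)(O[Si](CC)(CC)CC)[C@H]1Cc1c(O)c(C)c(O)c(C(=O)[C@@H](C)CC)c1O | intermediate
18 | (6R)-3,5-dihydroxy-6-methyl-6-(3-methylbut-2-en-1-yl)-2-[(2S)-2-methylbutanoyl]-4-{[(1S,2R,5R)-2-methyl-5-(prop-1-en-2-yl)-2-(triethylsilyloxy)cyclopentyl]methyl}cyclohexa-2,4-dien-1-one | C=C(C)[C@@H]1CC[C@@](C)(O[Si](CC)(CC)CC)[C@H]1CC1=C(O)[C@@](C)(CC=C(C)C)C(=O)C(C(=O)[C@@H](C)CC)=C1O | intermediate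
19 | (6R)-3,5-dihydroxy-4-{[(1S,2R,5R)-2-hydroxy-2-methyl-5-(prop-1-en-2-yl)cyclopentyl]methyl}-6-methyl-6-(3-methylbut-2-en-1-yl)-2-[(2S)-2-methylbutanoyl]cyclohexa-2,4-dien-1-one (CNP0299585.2) | C=C(C)[C@@H]1CC[C@@](C)(O)[C@H]1CC1=C(O)[C@@](C)(CC=C(C)C)C(=O)C(C(=O)[C@@H](C)CC)=C1O | target

**Step count and risks**

Total step count: 11. Longest linear sequence: 10 steps (steps 1–7, 9, 10 and 11, from (R)-carvone); step 8 is the one-step side branch.

The three steps most likely to fail:

Step 10. The ring is planar and fully substituted, so facial selectivity of the C–C bond formation may be poor, and alkylation may also occur at the other alkyl-bearing ring carbon or on oxygen. Fallback: the fallback sets out from 17 and gives up catalyst control. Classical base-mediated dearomative C-prenylation (prenyl bromide, NaOMe, MeOH, 0 °C) should give 18 together with the epimeric silyl ether F1, which differs only at the quaternary carbon. Because the terpenoid half is enantiopure the two are diastereomers and are separated by preparative HPLC. Pure 18 returns to the route at step 11.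

Step 9. Condensation of the hindered aldehyde may be slow, and this leaves time for loss of silanol by β-elimination or for tautomerisation of the quinone methide to an alkene that hydride transfer cannot reduce. Fallback: the fallback sets out from 15 and inverts the order of the last two bond formations. Compound 15 is prenylated first under the conditions of step 10, with whichever ligand enantiomer leads to 6R here, to give the dearomatised triketone core F2, which has one free ring CH between two carbonyls. This cyclic 1,3-dione-type C–H acid is the best-precedented substrate class for proline/dihydropyridine reductive alkylation. With 11 it should pass through the alkylidene triketone F3 (not isolated) and give 18 directly, where the route is rejoined.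

Step 5. Both epoxide carbons are fully substituted, so hydride may be delivered to the wrong one, or the epoxide may rearrange before it is opened. Fallback: the fallback sets out from 6 and brings in the oxygen without an epoxide. Conjugate borylation (CuCl, NaOtBu, a bisphosphine, B2pin2, MeOH, THF) anti to the isopropenyl group gives the boryl ester F4 as a mixture at the ester-bearing carbon. Oxidation with NaBO3·4H2O (retention at carbon) and equilibration of the ester-bearing carbon with NaOMe/MeOH should give the hydroxy ester F5, with the ester cis to OH and trans to both flanking carbon substituents. Reduction with LiAlH4 (THF, 0 °C) gives 9, where the route is rejoined.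

**Further compounds**

F1 | step 10 | (6S)-3,5-dihydroxy-6-methyl-6-(3-methylbut-2-en-1-yl)-2-[(2S)-2-methylbutanoyl]-4-{[(1S,2R,5R)-2-methyl-5-(prop-1-en-2-yl)-2-(triethylsilyloxy)cyclopentyl]methyl}cyclohexa-2,4-dien-1-one (6-epimer of 18) | C=C(C)[C@@H]1CC[C@@](C)(O[Si](CC)(CC)CC)[C@H]1CC1=C(O)[C@](C)(CC=C(C)C)C(=O)C(C(=O)[C@@H](C)CC)=C1O
F2 | step 9 | (6R)-3,5-dihydroxy-6-methyl-6-(3-methylbut-2-en-1-yl)-2-[(2S)-2-methylbutanoyl]cyclohexa-2,4-dien-1-one | C1=C(O)[C@@](C)(CC=C(C)C)C(=O)C(C(=O)[C@@H](C)CC)=C1O
F3 | step 9 | alkylidene triketone from F2 and 11 (Knoevenagel adduct at the free ring carbon of F2, stereocentres as in F2 and 11, alkene geometry not defined) | C=C(C)[C@@H]1CC[C@@](C)(O[Si](CC)(CC)CC)[C@H]1C=C1C(=O)[C@@](C)(CC=C(C)C)C(=O)C(C(=O)[C@@H](C)CC)=C1O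
F4 | step 5 | methyl (1RS,2S,5R)-2-methyl-5-(prop-1-en-2-yl)-2-(4,4,5,5-tetramethyl-1,3,2-dioxaborolan-2-yl)cyclopentane-1-carboxylate (mixture of epimers at C1) | C=C(C)[C@@H]1CC[C@@](C)(B2OC(C)(C)C(C)(C)O2)C1C(=O)OC
F5 | step 5 | methyl (1S,2R,5R)-2-hydroxy-2-methyl-5-(prop-1-en-2-yl)cyclopentane-1-carboxylate | C=C(C)[C@@H]1CC[C@@](C)(O)[C@H]1C(=O)OC
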